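Millimolar of substrate stands against micromolar of free enzyme, so the charge is best read as work per enzyme molecule.

| flask | substrate | free enzyme | temperature | remark | time |
|---|---|---|---|---|---|
| Wednesday's | 48 mM | 3.2 µM | −15 °C | run made earlier |  |
| ash | 32 mM | 3.2 µM | −15 °C |  | 10 h |
| elm | 32 mM | 3.2 µM | 25 °C |  | 10 h |
| maple | 32 mM | 3.2 µM | 45 °C |  | 10 h |
| alder | 32 mM | 3.2 µM | 5 °C |  | 10 h |

Ash, elm, maple and alder each charge c(substrate) = 32 mM and c(free enzyme) = 3.2 µM, so full conversion asks 10000 turnovers of each enzyme molecule. One enzyme molecule meets a fork at each step: it turns over again or it may be lost.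

Wednesday's run (percent of the substrate charged)

| time / h | target / % | substrate / % |
|---|---|---|
| 0.250 | 7.1 | 92.7 |
| 0.333 | 9.7 | 90.5 |
| 0.500 | 12.4 | 88.3 |
| 0.833 | 16.9 | 82.1 |
| 1.33 | 22.4 | 77.4 |
| 2.00 | 27.0 | 72.5 |
| 3.00 | 33.5 | 67.0 |

(standard deviation of a reading: 0.3 percentage points)

- the analysis behind the earlier runs scatters by 0.3 percentage points, standard deviation
- the earlier runs do not show what temperature does; that part of a forecast is a guess
- a reading or a percentage of target counts all its forms, free or not

At the last reading, substrate and target sum to 101%, so target can be read as the substrate gone. That reading, at 3.00 h, shows 5020 turnovers per enzyme molecule. This is the turnover count N, the field's total turnover number: target made per enzyme molecule charged. Target in percent is then N·c(free enzyme)/c(substrate).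

But the pace falls. It is 4260 h⁻¹ up to the first reading and 975 h⁻¹ between the last two, a fall by a factor of 4.37, with substrate still at 67.0%. Enzyme loss and hold-up by target are both open at this point.

* the best flask by amount of target, in percent of the substrate charged; "all alike" if 1.5 percentage points covers them all (ash / elm / maple / alder / all alike)
* amount of target at the end, in percent of the substrate charged, ash
* amount of target at the end, in percent of the substrate charged, elm
* amount of target at the end, in percent of the substrate charged, maple
* amount of target at the end, in percent of the substrate charged, alder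

Suppose N keeps gaining as it did from 1860 at 0.500 h, the same amount for each equal factor of time. Ash then reaches 7150, which is 71.5% of its charge. This is the present reckoning, and it leans high, since ash starts thinner than Wednesday's run. The other temperatures stay a guess.

The forecast names elm as the best flask, with 62% for ash, 94% for elm, 78% for maple and 90% for alder, and says of maple that “the enzyme may die early”.

The flasks give 64.4% in ash, below the reckoned figure, 87.9% in elm, 46.2% in maple and 79.8% in alder, so elm leads.

    free enzyme → unfolded enzyme (k = 1.70 × 10⁻⁴ min⁻¹, Ea = 257 kJ mol⁻¹)
    substrate + free enzyme → target + free enzyme, rate k2*[substrate]*[free enzyme]/(1 + ([substrate]/Km2)) (9.00 mM, k = 1.40 × 10⁵ L mol⁻¹ min⁻¹, Ea = 39.0 kJ mol⁻¹)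
    crystals ⇌ target, rate k3*(cs3 - [target]) while solid is left; crystals form when [target] > cs3 (solubility = 30.0 mM, k = 0.260 min⁻¹)
    2 free enzyme → spent catalyst (k = 75000 L mol⁻¹ min⁻¹, Ea = 41.0 kJ mol⁻¹)
    (constants at 25 °C)

In maple, the half-life of free enzyme by the step to unfolded enzyme is 0.10 h at 0.0329 h, against a run of 10 h, and the making of target has >99.9% of its turnover behind it by 2.00 h. By 5.00 h maple holds 0% of its catalyst as free enzyme, 21.6% as unfolded enzyme and 78.4% as spent catalyst, and N in maple stands at 4620 of the 10000 asked, below the 5020 of Wednesday's last reading, with target still 46.2% at 100 h. The neighbour of maple charged with 54 mM ends at 31.4%, a lower percentage, yet its N is higher, at 5300.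

The data come from a simulation for an exercise; the scatter is artificial.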